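The runs were generated by integration from invented constants, noise included.

The meeting resolved to carry one number from the green run to the new flasks, and to test it before any new flask was seen.

| flask | electrophile | nucleophile | protic impurity | remark | time |
|---|---|---|---|---|---|
| green | 0.34 M | 1.5 equiv | 0.50 M | run made earlier |  |
| Saturday's | 0.50 M | 1.50 equiv | 0.500 M |  | 50 min |
| Wednesday's | 0.50 M | 2.20 equiv | 0.500 M |  | 50 min |
| Friday's | 0.50 M | 3.40 equiv | 0.500 M |  | 50 min |

green run (percent of the electrophile charged)

| time / min | electrophile / % | target / % |
|---|---|---|
| 2.50 | 83 | 9 |
| 6.00 | 65 | 10 |
| 12.0 | 43 | 9 |
| 30.0 | 22 | 6 |

(readings scatter by 1.5 percentage points)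



1. part of the electrophile that has reacted at the end, Saturday's
2. part of the electrophile that has reacted at the end, Wednesday's
3. part of the electrophile that has reacted at the end, Friday's
4. what raising the equivalents of nucleophile from its lowest to its highest value here does to the part of the electrophile that has reacted (changes below 5 percentage points count as none) (it falls / no change / it rises)

Minutes. The first speaker noted that in the green run the electrophile's decay slows while the target stays small, and proposed counting one nucleophile lost per electrophile lost. The carried quantity is then the effective constant k_e, the second-order rate constant of that one-to-one count. With q the equivalents, c the electrophile charge and x the fraction of electrophile left, it obeys ln[(q − 1 + x)/(q x)] = k_e c (q − 1) t.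

The last green reading gives k_e = 0.153 /M/min, and the first gives 0.155 /M/min, which the speaker accepted given the scatter.

The second speaker noted that x stands twice in that relation, in numerator and denominator, and wrote it as x = (q − 1 + x)/(q E), with E = exp[k_e c (q − 1) t]. She put a first answer back in and went round until it stopped moving, which gives x = (q − 1)/(q E − 1). The meeting's reckoning for the part reacted is therefore 94.5% for Saturday's, 99.4% for Wednesday's and >99.9% for Friday's, a rise of 5.5 percentage points.

The forecast, entered next, gave 93%, 99% and 100%, with the trend as it rises. It put Saturday's lower than the meeting did, warning: “Some nucleophile may also be lost to the impurity”.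

The flask gives 91.8%, 99.5% and >99.9%, and the trend is it rises, by 8.2 points.

    electrophile + nucleophile → acid set free + target (k = 0.131 /M/min)
    nucleophile + acid set free ⇌ protonated nucleophile, settled at all times (K = 2850 /M)
    electrophile + target → side product (k = 0.970 /M/min)
    nucleophile + acid set free ⇌ idle adduct, settled at all times (K = 1.10 /M)
    nucleophile + protic impurity → quenched reagent (k = 0.0758 /M/min)

The forecast held. The main reason for the rise is the difference in equivalents of nucleophile: Friday's, put back to Saturday's equivalents, falls from >99.9% to 91.8%. The quench of nucleophile by protic impurity is one part of what holds Saturday's down: without that step Saturday's reaches 98.5% instead of 91.8%. The reckoning with k_e, at 0.153 /M/min, came within 2.7 points of Saturday's.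

Take Wednesday's flask with 0.550 equiv of nucleophile, where nucleophile is the limiting reagent: k_e gives 50.1% reacted. The simulation gives 42.1%, with 1.2% of the nucleophile left.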